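**Strategy.** The flavone is cut at C4–C4a. Because C4 is an aryl ketone lying ortho to O1 on ring A, ring C can be closed last by acylating ring A with a carboxylic acid that already hangs from the O1–C2 enol ether. A single intramolecular Friedel–Crafts acylation thus makes the C4–C4a bond and ring C at once. Its substrate is a (Z)-β-aryloxycinnamic acid in which the future C2 carries the 2,3-dimethoxyphenoxy group (future ring A) and a 3-bromo-4,5-dimethoxyphenyl group (future ring B), the bromine serving as an acid-stable placeholder for the 3'-hydroxyl. The substrate comes from oxa-Michael addition of a phenol to an arylpropiolate; bromine is exchanged for hydroxyl afterwards.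

Key step: step 4

Remark: the conjugate addition in step 3 is assumed to give mainly the Z enol ether by anti addition; any E isomer carried forward should equilibrate in the acid of step 4 through reversible protonation at C3.

**Step 1**
Reactants: 1 3-bromo-4,5-dimethoxybenzaldehyde
Product: 2 1-bromo-5-ethynyl-2,3-dimethoxybenzene
Conditions: dimethyl (1-diazo-2-oxopropyl)phosphonate, K2CO3, MeOH, 0 °C → rt
Reagents that add atoms: dimethyl (1-diazo-2-oxopropyl)phosphonate, CC(=O)C(=[N+]=[N-])P(=O)(OC)OC
Why: Seyferth–Gilbert homologation in the Ohira–Bestmann variant: methanolysis of the reagent releases the diazomethylphosphonate anion, which olefinates the non-enolisable aldehyde and, after loss of N2 and a 1,2-shift in the alkylidene carbene, should give the terminal alkyne while the aryl bromide and the methyl ethers are inert to K2CO3/MeOH.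

**Step 2**
Reactants: 2 1-bromo-5-ethynyl-2,3-dimethoxybenzene
Product: 4 ethyl 3-(3-bromo-4,5-dimethoxyphenyl)prop-2-ynoate, via lithium acetylide 3 (not isolated)
Conditions: LiN(SiMe3)2, THF, −78 °C; then ClCO2Et, −78 → 0 °C
Reagents that add atoms: ethyl chloroformate, CCOC(=O)Cl; LiN(SiMe3)2, [Li]N([Si](C)(C)C)[Si](C)(C)C (lithium of intermediate 3 only)
Why: Alkoxycarbonylation of a metal acetylide: the amide base removes only the alkyne C–H (no bromine–lithium exchange, unlike an alkyllithium) and the acetylide is C-acylated by the chloroformate at low temperature.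

**Step 3**
Reactants: 4 ethyl 3-(3-bromo-4,5-dimethoxyphenyl)prop-2-ynoate; 5 2,3-dimethoxyphenol
Product: 7 (Z)-3-(3-bromo-4,5-dimethoxyphenyl)-3-(2,3-dimethoxyphenoxy)acrylic acid, via ethyl ester 6 (not isolated)
Conditions: K2CO3 (20 mol %), DMSO, 80 °C; then LiOH, THF/H2O, 40 °C; then cold aq. HCl to pH 3
Reagents that add atoms: lithium hydroxide, [Li+].[OH-] (oxygen of the carboxylic acid OH)
Why: Base-catalysed oxa-Michael addition of the phenoxide to the β-carbon of the ynoate with anti protonation should set the Z geometry (aryloxy cis to the ester), and saponification in an alcohol-free medium then frees the acid without exchanging the aryloxy group; no stereocentre is formed.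

**Step 4**
Reactants: 7 (Z)-3-(3-bromo-4,5-dimethoxyphenyl)-3-(2,3-dimethoxyphenoxy)acrylic acid
Product: 8 3'-bromo-4',5',7,8-tetramethoxyflavone [2-(3-bromo-4,5-dimethoxyphenyl)-7,8-dimethoxy-4H-chromen-4-one]
Conditions: P2O5/CH3SO3H (Eaton's reagent, 1:10 w/w), rt → 45 °C; poured onto ice
Reagents that add atoms: none
Why: P2O5/CH3SO3H converts the acid into a mixed anhydride or acylium ion, which attacks C6 of the phenoxy ring (the future C4a) and, after loss of a proton from the arenium ion, gives the aryl ketone, so that the C4–C4a bond is formed by intramolecular Friedel–Crafts acylation. The closest known reaction type is the acid-promoted cyclisation of β-aryloxycinnamic acids to flavones in P2O5/CH3SO3H or polyphosphoric acid. Ring C closes as a six-membered ring, exo with respect to the acylium C=O and endo with respect to the arene bond C4a–C8a. No stereocentre is created. The step needs acylation of ring A and not of ring B: the Z geometry holds the acid next to the aryloxy group, C6 is the only free position ortho to the ether oxygen and is activated by the para methoxy group, whereas ring B is deactivated by bromine and could only close a strained five-membered indenone from the E isomer. Anhydrous conditions keep the enol ether from hydrolysis, and the aryl bromide and the four methyl ethers should tolerate the medium at 45 °C or below.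

**Step 5**
Reactants: 8 3'-bromo-4',5',7,8-tetramethoxyflavone
Product: 10 3'-hydroxy-4',5',7,8-tetramethoxyflavone, via pinacol boronate 9 (not isolated)
Conditions: PdCl2(dppf) (5 mol %), B2pin2, KOAc, 1,4-dioxane, 85 °C; then 30% aq. H2O2, THF, 0 °C → rt
Reagents that add atoms: hydrogen peroxide, OO (the 3'-oxygen); bis(pinacolato)diboron, CC1(C)OB(OC1(C)C)B1OC(C)(C)C(C)(C)O1 (boron of intermediate 9 only)
Why: Miyaura borylation (oxidative addition of the aryl bromide to zerovalent palladium, acetate-assisted transmetallation with B2pin2, reductive elimination) followed by hydroperoxide-induced 1,2-migration of the aryl group from boron to oxygen and hydrolysis should give the phenol, the acetate-buffered peroxide stage being mild enough for the pyranone.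

**Compound list**
1 | 3-bromo-4,5-dimethoxybenzaldehyde | COc1cc(C=O)cc(Br)c1OC | starting material
2 | 1-bromo-5-ethynyl-2,3-dimethoxybenzene | C#Cc1cc(Br)c(OC)c(OC)c1 | intermediate
3 | lithium (3-bromo-4,5-dimethoxyphenyl)acetylide | [Li]C#Cc1cc(Br)c(OC)c(OC)c1 | intermediate
4 | ethyl 3-(3-bromo-4,5-dimethoxyphenyl)prop-2-ynoate | CCOC(=O)C#Cc1cc(Br)c(OC)c(OC)c1 | intermediate
5 | 2,3-dimethoxyphenol | COc1cccc(O)c1OC | starting material
6 | ethyl (Z)-3-(3-bromo-4,5-dimethoxyphenyl)-3-(2,3-dimethoxyphenoxy)acrylate | CCOC(=O)/C=C(\Oc1cccc(OC)c1OC)c1cc(Br)c(OC)c(OC)c1 | intermediate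
7 | (Z)-3-(3-bromo-4,5-dimethoxyphenyl)-3-(2,3-dimethoxyphenoxy)acrylic acid | OC(=O)/C=C(\Oc1cccc(OC)c1OC)c1cc(Br)c(OC)c(OC)c1 | intermediate
8 | 3'-bromo-4',5',7,8-tetramethoxyflavone | COc1ccc2c(=O)cc(-c3cc(Br)c(OC)c(OC)c3)oc2c1OC | intermediate
9 | 4',5',7,8-tetramethoxy-3'-(4,4,5,5-tetramethyl-1,3,2-dioxaborolan-2-yl)flavone | COc1ccc2c(=O)cc(-c3cc(B4OC(C)(C)C(C)(C)O4)c(OC)c(OC)c3)oc2c1OC | intermediate
10 | 3'-hydroxy-4',5',7,8-tetramethoxyflavone | COc1cc(-c2cc(=O)c3ccc(OC)c(OC)c3o2)cc(O)c1OC | target

**Total step count:** 5
**Longest linear sequence:** 5 steps (1 → 2 → 4 → 7 → 8 → 10)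

**Steps most likely to fail**

Step 4 (ring closure). The strong acid may cleave the aryl vinyl ether before acylation, the reagent may sulfonylate the very electron-rich ring A, or isomerisation may be followed by closure onto ring B. The fallback builds the same flavone by a chalcone route that sets out from aldehyde 1. Claisen–Schmidt condensation of 1 with commercial 1-(2-hydroxy-3,4-dimethoxyphenyl)ethanone (SMILES CC(=O)c1ccc(OC)c(OC)c1O; KOH, EtOH, rt) should give (E)-3-(3-bromo-4,5-dimethoxyphenyl)-1-(2-hydroxy-3,4-dimethoxyphenyl)prop-2-en-1-one F1. Oxidative cyclisation of the chalcone with catalytic I2 in DMSO at 130 °C (oxa-Michael closure, then iodine-mediated dehydrogenation) should give bromoflavone 8, where the route is rejoined.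

Step 3 (conjugate addition and saponification). The addition may be slow because the para methoxy group of ring B deactivates the β-carbon of the ynoate, geometric control may be lost, or hydroxide may displace the aryloxide during saponification. The fallback replaces conjugate addition by a copper-catalysed vinyl C–O coupling and sets out from ynoate 4. Hydroiodination (NaI, AcOH, 110 °C) should give, by anti addition, ethyl (Z)-3-(3-bromo-4,5-dimethoxyphenyl)-3-iodoacrylate F2. Ullmann-type coupling of this vinyl iodide with phenol 5 (CuI (copper monoiodide), N,N-dimethylglycine, Cs2CO3, 1,4-dioxane, 80 °C) proceeds with retention at the vinyl carbon and should give ester 6, now isolated, where the route is rejoined. The ester is then saponified as in step 3 to acid 7. The vinyl iodide should react much faster than the aryl bromide.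

Step 5 (bromide to phenol). Hydrodebromination may compete with borylation, or the peroxide may attack the pyranone ring. The fallback sets out from bromoflavone 8 and uses a palladium-catalysed C–O coupling with benzyl alcohol ([Pd(allyl)Cl]2, RockPhos, Cs2CO3, toluene, 90 °C), which should give 3'-benzyloxy-4',5',7,8-tetramethoxyflavone F3. Hydrogenolysis of the benzyl ether (H2, Pd/C, EtOAc, rt) should then give target 10.

**Further compounds**
F1 | step 4 | (E)-3-(3-bromo-4,5-dimethoxyphenyl)-1-(2-hydroxy-3,4-dimethoxyphenyl)prop-2-en-1-one | O=C(/C=C/c1cc(Br)c(OC)c(OC)c1)c1ccc(OC)c(OC)c1O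
F2 | step 3 | ethyl (Z)-3-(3-bromo-4,5-dimethoxyphenyl)-3-iodoacrylate | CCOC(=O)/C=C(\I)c1cc(Br)c(OC)c(OC)c1
F3 | step 5 | 3'-benzyloxy-4',5',7,8-tetramethoxyflavone | COc1ccc2c(=O)cc(-c3cc(OCc4ccccc4)c(OC)c(OC)c3)oc2c1OC
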